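**Plan**
- Cuts: the butenolide at C13=C14 (ring-closing metathesis) and C12–C13 (asymmetric Morita–Baylis–Hillman); C8=C17 (Wittig); C4–C18 (enolate methylation); then both decalin rings at once through C5–C10 and C3–C4 (intramolecular Diels–Alder); C2–C1, C4=C5 and C10–C20 of the open-chain triene (Suzuki, cross-metathesis, carboalumination); C8–C9 (aldol).
- Enabling feature: ring A is a cyclohexane in which C1–C2 can be an alkene and C3 carries oxygen. C3=C2–C1=C10 is therefore a diene with a heteroatom at C3 (boron as oxygen placeholder), C4=C5 is an enoate whose ester carbon is C19, and the four-carbon chain C6–C9 joining C5 to C10 becomes ring B.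
- Forward order: syn-aldol (C8–C9) → alkyne → (E)-vinyl iodide (C20 in) → enoate → (E,E)-dienylboronate → cycloaddition closes ring B and ring A together → C–B to C–O, C3/C8 ketones, C17 and C18 in, reductions → C12 aldehyde → lactone.
- Helpers removed later: boron (step 10), the C8 silyl ether oxygen (becomes C17 methylene, steps 10–12), the C1=C2 alkene and benzyl group (step 14), the acetonide (step 20).
- Stereochemistry: C9 (and the temporary C8 carbinol) from the auxiliary-controlled aldol; C5 and C10 in the cycloaddition (alkene geometries, ester endo, C8/C9 groups equatorial in the chair tether); C4 by methylation anti to C20; C3 by axial hydride attack; C12 by the β-isocupreidine catalyst.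

Key step: step 9

Remark: labdane numbering is used (C1–C10 decalin, C11–C16 side chain and lactone, C17 exocyclic methylene, C18 methyl and C19 oxygenated carbon on C4, C20 methyl on C10); α is the ring face that carries C20, β the opposite face.

Step 1
Reactants: 1 (R)-4-benzyl-1,3-thiazolidine-2-thione; 2 4-(benzyloxy)butanoic acid
Product: 3 (R)-4-benzyl-3-[4-(benzyloxy)butanoyl]-1,3-thiazolidine-2-thione
Conditions: DCC, DMAP (cat.), CH2Cl2, 0 °C → rt
Reagents that add atoms: none
Why: Carbodiimide-mediated N-acylation (Steglich type) of the auxiliary brings in C9–C12 with C10 as the acyl carbon and creates no stereocentre.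

Step 2
Reactants: 3 (R)-4-benzyl-3-[4-(benzyloxy)butanoyl]-1,3-thiazolidine-2-thione; 4 pent-4-enal
Product: 6 (R)-4-benzyl-3-{(2R,3S)-2-[2-(benzyloxy)ethyl]-3-hydroxyhept-6-enoyl}-1,3-thiazolidine-2-thione, via chlorotitanium Z-enolate 5 (not isolated)
Conditions: TiCl4, iPr2NEt, N-methyl-2-pyrrolidinone, CH2Cl2, 0 °C; then 4, −78 → 0 °C
Reagents that add atoms: none
Why: In this titanium-mediated Evans-type syn-aldol the Z-enolate 5 should add through a closed Zimmerman–Traxler chair to the aldehyde face left open by the benzyl group of the (R)-auxiliary, setting C9 (R) and C8 (S) as the syn pair.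

Step 3
Reactants: 6 (R)-4-benzyl-3-{(2R,3S)-2-[2-(benzyloxy)ethyl]-3-hydroxyhept-6-enoyl}-1,3-thiazolidine-2-thione
Product: 7 triethylsilyl ether of 6
Conditions: Et3SiOTf, 2,6-lutidine, CH2Cl2, −78 °C
Reagents that add atoms: triethylsilyl trifluoromethanesulfonate, CC[Si](CC)(CC)OS(=O)(=O)C(F)(F)F
Why: Silyl triflate silylation of the secondary carbinol blocks retro-aldol cleavage and later conjugate addition of the C8 oxygen to the enoate.

Step 4
Reactants: 7 triethylsilyl ether of 6
Product: 8 (2R,3S)-2-[2-(benzyloxy)ethyl]-3-(triethylsilyloxy)hept-6-enal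
Conditions: iBu2AlH, CH2Cl2, −78 °C
Reagents that add atoms: none
Why: Hydride reduction of the activated N-acylthiazolidinethione should stop at the aldehyde through a stable aluminium hemiaminal and release the auxiliary without touching C9.

Step 5
Reactants: 8 (2R,3S)-2-[2-(benzyloxy)ethyl]-3-(triethylsilyloxy)hept-6-enal
Product: 9 (3S,4S)-3-[2-(benzyloxy)ethyl]-4-(triethylsilyloxy)oct-7-en-1-yne
Conditions: dimethyl (1-diazo-2-oxopropyl)phosphonate, K2CO3, MeOH, 0 °C → rt
Reagents that add atoms: dimethyl (1-diazo-2-oxopropyl)phosphonate, COP(=O)(OC)C(=[N+]=[N-])C(C)=O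
Why: Ohira–Bestmann (Seyferth–Gilbert) homologation under weakly basic conditions turns the aldehyde carbon (C10) into the alkyne and adds C1, and the α-stereocentre should be kept at low temperature.

Step 6
Reactants: 9 (3S,4S)-3-[2-(benzyloxy)ethyl]-4-(triethylsilyloxy)oct-7-en-1-yne
Product: 11 (1E,3S,4S)-3-[2-(benzyloxy)ethyl]-1-iodo-2-methyl-4-(triethylsilyloxy)octa-1,7-diene, via alkenyldimethylalane 10 (not isolated)
Conditions: AlMe3, Cp2ZrCl2 (0.3 equiv), H2O (1 equiv), CH2Cl2, −20 °C; then I2, THF, −20 → 0 °C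
Reagents that add atoms: trimethylaluminium, C[Al](C)C; iodine, II
Why: Zirconium-catalysed Negishi carboalumination adds methyl (C20) and aluminium syn across the terminal alkyne with methyl on the internal carbon, and iodinolysis with retention should give the (E)-vinyl iodide while the isolated terminal alkene stays inert.

Step 7
Reactants: 11 (1E,3S,4S)-3-[2-(benzyloxy)ethyl]-1-iodo-2-methyl-4-(triethylsilyloxy)octa-1,7-diene; 12 methyl acrylate
Product: 13 methyl (2E,6S,7S,8E)-7-[2-(benzyloxy)ethyl]-9-iodo-8-methyl-6-(triethylsilyloxy)nona-2,8-dienoate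
Conditions: 12 (5 equiv), RuCl2(=CH-C6H4-2-OiPr)(H2IMes) (second-generation Hoveyda–Grubbs catalyst, 3 mol %), CH2Cl2, 40 °C
Reagents that add atoms: none
Why: Olefin cross-metathesis of the monosubstituted alkene with the acrylate should give the (E)-enoate (C4=C5, C19 as ester carbon), the hindered iodo-substituted alkene not engaging the catalyst.

Step 8
Reactants: 13 methyl (2E,6S,7S,8E)-7-[2-(benzyloxy)ethyl]-9-iodo-8-methyl-6-(triethylsilyloxy)nona-2,8-dienoate; 14 (E)-1,2-bis(4,4,5,5-tetramethyl-1,3,2-dioxaborolan-2-yl)ethene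
Product: 15 methyl (2E,6S,7S,8E,10E)-7-[2-(benzyloxy)ethyl]-8-methyl-11-(4,4,5,5-tetramethyl-1,3,2-dioxaborolan-2-yl)-6-(triethylsilyloxy)undeca-2,8,10-trienoate
Conditions: 14 (3 equiv), PdCl2(dppf) (5 mol %), Cs2CO3, THF/H2O, 45 °C
Reagents that add atoms: none
Why: Suzuki–Miyaura coupling proceeds with retention at both partners and, with the diboron reagent in excess, should stop after one coupling to give the (E,E)-dienylboronate C3=C2–C1=C10.

Step 9
Reactants: 15 methyl (2E,6S,7S,8E,10E)-7-[2-(benzyloxy)ethyl]-8-methyl-11-(4,4,5,5-tetramethyl-1,3,2-dioxaborolan-2-yl)-6-(triethylsilyloxy)undeca-2,8,10-trienoate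
Product: 16 trans-fused 3β-boryl Δ1-octalin 4β-methyl ester (full description in the compound list)
Conditions: EtAlCl2 (1.5 equiv), CH2Cl2, −78 → 0 °C
Reagents that add atoms: none
Why: EtAlCl2 binds the ester carbonyl and the C4=C5 enoate should add suprafacially across the C3=C2–C1=C10 dienylboronate in a concerted, asynchronous [4+2] cycloaddition, the closest known reaction types being the Lewis-acid-promoted intramolecular Diels–Alder reaction of (E,E,E)-trienoates to trans-fused bicycles and the Diels–Alder reaction of 1-boryl-1,3-dienes. Ring A closes as the cyclohexene of the [4+2] event (bonds C5–C10 and C3–C4), and ring B closes in the same event as a six-membered ring through the C5–C10 bond, because the four-carbon tether C6–C9 joins the dienophile carbon C5 to the diene terminus C10 and folds as a chair. C10 is fixed by the (E)-C1=C10 geometry (tether outside, C20 inside) and C5 by the endo orientation of the ester of the (E)-enoate, which together should give the trans ring fusion (C20 α, H-5 β); the same endo transition state puts the C4 ester β and the (E)-alkenylboron geometry puts boron β at C3, both centres being reset in later steps. The absolute sense follows from C8 and C9, whose silyloxy and benzyloxyethyl groups are both equatorial in the chair tether only for addition to the diene face that gives the shown isomer, the other face forcing the silyl ether 1,3-diaxial to C20. The step needs endo over exo selectivity, secured by the Lewis acid and the E-enoate, and π-facial selectivity, secured by the syn C8/C9 pair from step 2; the regiochemistry is fixed by the tether and agrees with the ortho preference of 1-boryl dienes.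

Step 10
Reactants: 16 trans-fused 3β-boryl Δ1-octalin 4β-methyl ester
Product: 18 3β,8β-dihydroxy Δ1-octalin 4β-methyl ester, via allylic alcohol silyl ether 17 (not isolated)
Conditions: NaBO3·4H2O, THF/H2O, rt; then 1 M HCl, THF, rt
Reagents that add atoms: sodium perborate, [Na+].[O-]B1OO1
Why: Perborate oxidation of the allylic C–B bond proceeds by 1,2-migration from boron to oxygen with retention and without allylic shift, and dilute acid should then cleave the triethylsilyl ether.

Step 11
Reactants: 18 3β,8β-dihydroxy Δ1-octalin 4β-methyl ester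
Product: 19 Δ1-3,8-dioxo-octalin 4-methyl ester
Conditions: Dess–Martin periodinane (3 equiv), CH2Cl2, rt
Reagents that add atoms: none
Why: Dess–Martin oxidation should convert both secondary carbinols, giving the Δ1-en-3-one (a β-keto ester at C4) and the C8 ketone, so that the temporary C3 and C8 configurations are erased on purpose.

Step 12
Reactants: 19 Δ1-3,8-dioxo-octalin 4-methyl ester
Product: 21 8(17)-methylene Δ1-3-oxo-octalin 4-methyl ester, via potassium enolate 20 (not isolated)
Conditions: Ph3PCH3Br (4 equiv), KOtBu (4 equiv), THF, 0 °C → rt; aq. NH4Cl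
Reagents that add atoms: methyltriphenylphosphonium bromide, C[P+](c1ccccc1)(c1ccccc1)c1ccccc1.[Br-]
Why: In this Wittig methylenation the base first converts the acidic β-keto ester into the unreactive enolate 20, so the ylide should attack only the C8 ketone, and C9 can only settle in its equatorial, thermodynamically preferred configuration.

Step 13
Reactants: 21 8(17)-methylene Δ1-3-oxo-octalin 4-methyl ester
Product: 22 4β-methyl-8(17)-methylene Δ1-3-oxo-octalin 4α-methyl ester
Conditions: MeI, K2CO3, acetone, rt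
Reagents that add atoms: iodomethane, CI
Why: C-Alkylation of the β-keto ester enolate, in which iodomethane should approach C4 from the β face, away from the axial C20 on C10, so that C18 becomes equatorial and the ester (C19) axial.

Step 14
Reactants: 22 4β-methyl-8(17)-methylene Δ1-3-oxo-octalin 4α-methyl ester
Product: 23 saturated 3-oxo 4α-methyl ester with free C12 hydroxyl
Conditions: Li, NH3(l), THF, −78 °C; then NH4Cl
Reagents that add atoms: none
Why: Dissolving-metal (Birch-type) reduction should saturate the enone by way of its lithium enolate and cleave the benzyl ether, while the isolated exocyclic alkene is not reduced and no new stereocentre arises.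

Step 15
Reactants: 23 saturated 3-oxo 4α-methyl ester with free C12 hydroxyl
Product: 24 3α,12,19-triol
Conditions: LiAlH4, THF, −78 °C → rt
Reagents that add atoms: none
Why: In this hydride reduction the C3 ketone should react first, at low temperature, by axial attack from the β face away from the axial C4 ester, giving the equatorial 3α-alcohol, and on warming the ester is reduced to the C19 carbinol.

Step 16
Reactants: 24 3α,12,19-triol
Product: 25 3α,19-O-isopropylidene 12-alcohol
Conditions: Me2C(OMe)2, PPTS (cat.), acetone, rt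
Reagents that add atoms: 2,2-dimethoxypropane, COC(C)(C)OC
Why: Acid-catalysed transketalisation should selectively form the six-membered isopropylidene acetal of the cis-disposed 3,19-diol and leave the C12 hydroxyl free.

Step 17
Reactants: 25 3α,19-O-isopropylidene 12-alcohol
Product: 26 3α,19-O-isopropylidene 12-aldehyde
Conditions: TEMPO (cat.), PhI(OAc)2, CH2Cl2, rt
Reagents that add atoms: none
Why: Oxoammonium-mediated (TEMPO) oxidation of the primary alcohol should give the aldehyde under non-epimerising conditions that the acetonide and the alkene tolerate.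

Step 18
Reactants: 26 3α,19-O-isopropylidene 12-aldehyde; 27 1,1,1,3,3,3-hexafluoropropan-2-yl acrylate; 28 prop-2-en-1-ol
Product: 30 allyl (12R)-2-methylene-3-hydroxy ester, via hexafluoroisopropyl ester 29 (not isolated)
Conditions: 27 (1.3 equiv), β-isocupreidine (0.2 equiv), DMF, −55 °C; then 28, Et3N, 0 °C → rt
Reagents that add atoms: none
Why: In this asymmetric Morita–Baylis–Hillman reaction the bifunctional cinchona catalyst adds to the activated acrylate and directs the aldol step to one aldehyde face, which should set C12 as R under catalyst control, and the activated ester is then transesterified by the allylic alcohol.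

Step 19
Reactants: 30 allyl (12R)-2-methylene-3-hydroxy ester
Product: 31 3α,19-O-isopropylidene derivative of the target
Conditions: RuCl2(=CHPh)(PCy3)(H2IMes) (second-generation Grubbs catalyst, 5 mol %), CH2Cl2, 40 °C
Reagents that add atoms: none
Why: Ring-closing metathesis between the allyl group and the 1,1-disubstituted acrylate alkene should close the five-membered butenolide (C13=C14) faster than any reaction at the hindered exocyclic methylene.

Step 20
Reactants: 31 3α,19-O-isopropylidene derivative of the target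
Product: 32 CNP0270153.1 (14-deoxy-12R-hydroxyandrographolide)
Conditions: AcOH/H2O (4:1), rt
Reagents that add atoms: none
Why: Mild acid hydrolysis of the isopropylidene acetal should free the 3,19-diol without ionising the C12 carbinol, which is deactivated by the electron-poor butenolide.

**Compound list**
1 | (R)-4-benzyl-1,3-thiazolidine-2-thione | S=C1N[C@H](Cc2ccccc2)CS1 | starting material
2 | 4-(benzyloxy)butanoic acid | OC(=O)CCCOCc1ccccc1 | starting material
3 | (R)-4-benzyl-3-[4-(benzyloxy)butanoyl]-1,3-thiazolidine-2-thione | O=C(CCCOCc1ccccc1)N1C(=S)SC[C@H]1Cc1ccccc1 | intermediate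
4 | pent-4-enal | C=CCCC=O | starting material
5 | chlorotitanium (Z)-enolate of 3 | Cl[Ti](Cl)(Cl)O/C(=C\CCOCc1ccccc1)N1C(=S)SC[C@H]1Cc1ccccc1 | intermediate
6 | (R)-4-benzyl-3-{(2R,3S)-2-[2-(benzyloxy)ethyl]-3-hydroxyhept-6-enoyl}-1,3-thiazolidine-2-thione | C=CCC[C@H](O)[C@@H](CCOCc1ccccc1)C(=O)N1C(=S)SC[C@H]1Cc1ccccc1 | intermediate
7 | triethylsilyl ether of 6 | C=CCC[C@H](O[Si](CC)(CC)CC)[C@@H](CCOCc1ccccc1)C(=O)N1C(=S)SC[C@H]1Cc1ccccc1 | intermediate
8 | (2R,3S)-2-[2-(benzyloxy)ethyl]-3-(triethylsilyloxy)hept-6-enal | C=CCC[C@H](O[Si](CC)(CC)CC)[C@@H](CCOCc1ccccc1)C=O | intermediate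
9 | (3S,4S)-3-[2-(benzyloxy)ethyl]-4-(triethylsilyloxy)oct-7-en-1-yne | C=CCC[C@H](O[Si](CC)(CC)CC)[C@@H](CCOCc1ccccc1)C#C | intermediate
10 | (E)-alkenyldimethylalane from 9 (methyl on C10, aluminium on C1) | C=CCC[C@H](O[Si](CC)(CC)CC)[C@@H](CCOCc1ccccc1)/C(C)=C/[Al](C)C | intermediate
11 | (1E,3S,4S)-3-[2-(benzyloxy)ethyl]-1-iodo-2-methyl-4-(triethylsilyloxy)octa-1,7-diene | C=CCC[C@H](O[Si](CC)(CC)CC)[C@@H](CCOCc1ccccc1)/C(C)=C/I | intermediate
12 | methyl acrylate | C=CC(=O)OC | starting material
13 | methyl (2E,6S,7S,8E)-7-[2-(benzyloxy)ethyl]-9-iodo-8-methyl-6-(triethylsilyloxy)nona-2,8-dienoate | COC(=O)/C=C/CC[C@H](O[Si](CC)(CC)CC)[C@@H](CCOCc1ccccc1)/C(C)=C/I | intermediate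
14 | (E)-1,2-bis(4,4,5,5-tetramethyl-1,3,2-dioxaborolan-2-yl)ethene | CC1(C)OB(/C=C/B2OC(C)(C)C(C)(C)O2)OC1(C)C | starting material
15 | methyl (2E,6S,7S,8E,10E)-7-[2-(benzyloxy)ethyl]-8-methyl-11-(4,4,5,5-tetramethyl-1,3,2-dioxaborolan-2-yl)-6-(triethylsilyloxy)undeca-2,8,10-trienoate | COC(=O)/C=C/CC[C@H](O[Si](CC)(CC)CC)[C@@H](CCOCc1ccccc1)/C(C)=C/C=C/B1OC(C)(C)C(C)(C)O1 | intermediate
16 | cycloadduct: trans-fused Δ1-octalin with 3β-pinacolboryl, 4β-CO2Me (4α-H), 5β-H, 8β-OSiEt3, 9α-CH2CH2OBn (9β-H), 10α-CH3 | CC[Si](CC)(CC)O[C@H]1CC[C@@H]2[C@@H](C(=O)OC)[C@@H](B3OC(C)(C)C(C)(C)O3)C=C[C@@]2(C)[C@@H]1CCOCc1ccccc1 | intermediate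
17 | 3β-hydroxy analogue of 16 (8β-OSiEt3 kept) | CC[Si](CC)(CC)O[C@H]1CC[C@@H]2[C@@H](C(=O)OC)[C@@H](O)C=C[C@@]2(C)[C@@H]1CCOCc1ccccc1 | intermediate
18 | 3β,8β-diol: Δ1-octalin with 4β-CO2Me, 9α-CH2CH2OBn, 10α-CH3 | O[C@H]1CC[C@@H]2[C@@H](C(=O)OC)[C@@H](O)C=C[C@@]2(C)[C@@H]1CCOCc1ccccc1 | intermediate
19 | Δ1-3,8-dioxo-octalin 4-methyl ester (β-keto ester, C4 epimerisable, drawn 4β-CO2Me) | O=C1CC[C@@H]2[C@@H](C(=O)OC)C(=O)C=C[C@@]2(C)[C@@H]1CCOCc1ccccc1 | intermediate
20 | potassium enolate of 19 (C3–O−, C3=C4) | O=C1CC[C@@H]2C(C(=O)OC)=C([O-])C=C[C@@]2(C)[C@@H]1CCOCc1ccccc1.[K+] | intermediate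
21 | 8(17)-methylene Δ1-3-oxo-octalin 4-methyl ester (C4 epimerisable, drawn 4β-CO2Me) | C=C1CC[C@@H]2[C@@H](C(=O)OC)C(=O)C=C[C@@]2(C)[C@@H]1CCOCc1ccccc1 | intermediate
22 | 4β-methyl (C18), 4α-CO2Me (C19) 8(17)-methylene Δ1-en-3-one, 12-O-benzyl | C=C1CC[C@@H]2[C@](C)(C(=O)OC)C(=O)C=C[C@@]2(C)[C@@H]1CCOCc1ccccc1 | intermediate
23 | saturated 3-ketone: 4β-methyl, 4α-CO2Me, 8(17)-methylene, 9α-CH2CH2OH | C=C1CC[C@@H]2[C@](C)(C(=O)OC)C(=O)CC[C@@]2(C)[C@@H]1CCO | intermediate
24 | 3α,12,19-triol (3α-OH equatorial, 4α-CH2OH, 4β-CH3, 8(17)-methylene, 9α-CH2CH2OH) | C=C1CC[C@@H]2[C@](C)(CO)[C@H](O)CC[C@@]2(C)[C@@H]1CCO | intermediate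
25 | 3α,19-O-isopropylidene acetal of 24 (C12–OH free) | C=C1CC[C@@H]2[C@](C)(COC(C)(C)O3)[C@H]3CC[C@@]2(C)[C@@H]1CCO | intermediate
26 | 3α,19-O-isopropylidene 12-aldehyde | C=C1CC[C@@H]2[C@](C)(COC(C)(C)O3)[C@H]3CC[C@@]2(C)[C@@H]1CC=O | intermediate
27 | 1,1,1,3,3,3-hexafluoropropan-2-yl acrylate | C=CC(=O)OC(C(F)(F)F)C(F)(F)F | starting material
28 | prop-2-en-1-ol (allyl alcohol) | C=CCO | starting material
29 | hexafluoroisopropyl 2-methylene-3-hydroxy ester, (12R), acetonide kept | C=C1CC[C@@H]2[C@](C)(COC(C)(C)O3)[C@H]3CC[C@@]2(C)[C@@H]1C[C@@H](O)C(=C)C(=O)OC(C(F)(F)F)C(F)(F)F | intermediate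
30 | allyl 2-methylene-3-hydroxy ester, (12R), acetonide kept | C=C1CC[C@@H]2[C@](C)(COC(C)(C)O3)[C@H]3CC[C@@]2(C)[C@@H]1C[C@@H](O)C(=C)C(=O)OCC=C | intermediate
31 | 3α,19-O-isopropylidene derivative of the target (butenolide closed, 12R) | C=C1CC[C@@H]2[C@](C)(COC(C)(C)O3)[C@H]3CC[C@@]2(C)[C@@H]1C[C@@H](O)C1=CCOC1=O | intermediate
32 | CNP0270153.1, 14-deoxy-12R-hydroxyandrographolide | C=C1CC[C@@H]2[C@](C)(CO)[C@H](O)CC[C@@]2(C)[C@@H]1C[C@@H](O)C1=CCOC1=O | target

**Totals**
Total step count: 20. Longest linear sequence: 20 steps (steps 1–20, from 1 and 2 to 32).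

**Steps most likely to fail**

Step 9. The cycloaddition may be slow because the diene carries an inside methyl group and an electron-poor boron substituent, so that Lewis-acid-induced loss of boron or erosion of the endo preference (cis-fused isomer) could compete. The fallback drops boron and brings the C3 oxygen in after ring formation. It sets out from 13: Suzuki–Miyaura coupling with vinylboronic acid pinacol ester (PdCl2(dppf), Cs2CO3) should give the boron-free triene F1. EtAlCl2-promoted intramolecular Diels–Alder reaction of F1 should give the trans-fused Δ1-octalin ester F2. Allylic oxidation at C3, the only allylic methylene (CrO3, 3,5-dimethylpyrazole, CH2Cl2, −20 °C), should give the enone silyl ether F3. Dilute HCl in THF should remove the silyl group to give the hydroxy enone F4, and Dess–Martin oxidation returns to the route at 19.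

Step 18. Amine-catalysed addition to a β-branched aliphatic aldehyde may be slow and incomplete, with dioxanone by-products and insufficient facial selectivity at C12. The fallback separates bond formation from stereocontrol. It sets out from 26: aldol addition of the lithium enolate of 3-(phenylselanyl)oxolan-2-one (LiN(iPr)2, THF, −78 °C) should give the β-hydroxy selenide F5 as a diastereomer mixture. Oxidation with H2O2 and pyridine and selenoxide syn-elimination toward C14 should give 31 together with its C12 epimer F6. Dess–Martin oxidation of the mixture should give the 12-ketone F7. CBS reduction with the (S)-methyl-oxazaborolidine and BH3·SMe2, the butenolide acting as the large group, returns to the route at 31.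

Step 14. Over-reduction of the hindered ester or incomplete cleavage of the benzyl ether may occur under the dissolving-metal conditions. The fallback separates the two tasks and postpones debenzylation until no ester is left. It sets out from 22: conjugate reduction with [(Ph3P)CuH]6 in benzene should give the saturated keto ester benzyl ether F8. LiAlH4 (THF, −78 °C → rt) should give the 3α,19-diol benzyl ether F9. Me2C(OMe)2 with PPTS should give the acetonide benzyl ether F10. Na in NH3(l)/THF at −78 °C then cleaves the benzyl ether and returns to the route at 25.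

**Further compounds**
F1 | step 9 | methyl (2E,6S,7S,8E)-7-[2-(benzyloxy)ethyl]-8-methyl-6-(triethylsilyloxy)undeca-2,8,10-trienoate | COC(=O)/C=C/CC[C@H](O[Si](CC)(CC)CC)[C@@H](CCOCc1ccccc1)/C(C)=C/C=C
F2 | step 9 | trans-fused Δ1-octalin with 4β-CO2Me, 8β-OSiEt3, 9α-CH2CH2OBn, 10α-CH3 and CH2 at C3 | CC[Si](CC)(CC)O[C@H]1CC[C@@H]2[C@@H](C(=O)OC)CC=C[C@@]2(C)[C@@H]1CCOCc1ccccc1
F3 | step 9 | Δ1-en-3-one of F2 (8β-OSiEt3 kept) | CC[Si](CC)(CC)O[C@H]1CC[C@@H]2[C@@H](C(=O)OC)C(=O)C=C[C@@]2(C)[C@@H]1CCOCc1ccccc1
F4 | step 9 | 8β-hydroxy Δ1-en-3-one 4-methyl ester | O[C@H]1CC[C@@H]2[C@@H](C(=O)OC)C(=O)C=C[C@@]2(C)[C@@H]1CCOCc1ccccc1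
F5 | step 18 | β-hydroxy selenide: 12-hydroxy-13-(phenylselanyl) saturated lactone, acetonide kept, C12 and C13 mixed | C=C1CC[C@@H]2[C@](C)(COC(C)(C)O3)[C@H]3CC[C@@]2(C)[C@@H]1CC(O)C1([Se]c2ccccc2)CCOC1=O
F6 | step 18 | (12S) epimer of 31 | C=C1CC[C@@H]2[C@](C)(COC(C)(C)O3)[C@H]3CC[C@@]2(C)[C@@H]1C[C@H](O)C1=CCOC1=O
F7 | step 18 | 12-oxo butenolide, acetonide kept | C=C1CC[C@@H]2[C@](C)(COC(C)(C)O3)[C@H]3CC[C@@]2(C)[C@@H]1CC(=O)C1=CCOC1=O
F8 | step 14 | saturated 3-ketone 4α-methyl ester, 12-O-benzyl | C=C1CC[C@@H]2[C@](C)(C(=O)OC)C(=O)CC[C@@]2(C)[C@@H]1CCOCc1ccccc1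
F9 | step 14 | 3α,19-diol, 12-O-benzyl | C=C1CC[C@@H]2[C@](C)(CO)[C@H](O)CC[C@@]2(C)[C@@H]1CCOCc1ccccc1
F10 | step 14 | 3α,19-O-isopropylidene acetal, 12-O-benzyl | C=C1CC[C@@H]2[C@](C)(COC(C)(C)O3)[C@H]3CC[C@@]2(C)[C@@H]1CCOCc1ccccc1
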